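## The problem

Mururin C (25) is a flat 2-arylbenzofuran: ring A (C3a to C7a) is fused to the furan, ring B sits on C2 and C3 carries a formyl group. It has no stereocentre, so the whole difficulty is positional. Ring A needs a methoxy group at C7, next to the ring-fusion carbon C7a, and a 3-hydroxypropyl chain at C5, with C4 and C6 unsubstituted. Ring B is a pyrogallol in which one outer oxygen is methylated and the other two are free, so its three oxygens must be told apart from the start. The free catechol is oxidised by air in base and by any reagent that would make the aldehyde; the aldehyde is a vinylogous formate that tolerates acid but not hydride or forcing hydrogenation; the side-chain alcohol must not be oxidised when C3 is. The aldehyde therefore has to be made while the catechol is still masked, and the masks must come off without oxidant or reductant. The feature to exploit is the 1,3-relationship of O7 and C5, with O7 next to C7a: this is the resorcinol pattern produced when a ketene on a furan β-carbon (future C3a) takes up an oxygenated alkyne and the resulting dienylketene closes onto the neighbouring free α-carbon (future C7a).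

## Retrosynthesis

**End game, 25 back to 22.** No skeletal bond is cut. The two ring B phenols and the side-chain alcohol of 25 are traced to two methoxymethyl ethers and one silyl ether in aldehyde 24, so a single acid treatment releases all three. Benzyl ethers were set aside because their removal would expose the aldehyde to hydrogenation or to a strong Lewis acid. The aldehyde goes back through alcohol 23 to ethyl ester 22, because an ester at C3 survives the diazo, photochemical and organoborane chemistry that an aldehyde would not. The forward steps must reduce a hindered conjugated ester and then oxidise only the benzofuranylmethanol.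

**C5 side chain, 22 to 19 and 20.** The C5–CH2 bond is cut. The ring-forming step needs a heteroatom-activated alkyne, so C5 necessarily arrives as oxygen. That is turned to advantage: the silyl ether of 17 is exchanged through phenol 18 for the triflate of 19, which couples with alkylborane 21 made from allyl silyl ether 20. Methyl ether 17 comes from phenol 16, whose C7 hydroxyl is the only free one. The forward reactions need a fluoride cleavage that spares the ester and acetals, and an sp2–sp3 coupling on an electron-rich aryl triflate.

**Ring A, 16 to 9 and 12.** The C6–C7, C4–C5 and C7–C7a bonds are cut, which removes ring A entirely. Building the furan onto a preformed ring A would require a 1,2,3,5-tetrasubstituted arene with both oxygens already differentiated. This cut instead delivers O7 as a free phenol and O5 as a silyl ether in one operation. The precursors are a trisubstituted furan, diazoketone 9, and a two-carbon alkyne 12; the intermediates are ketene 13, cyclobutenone 14 and dienylketene 15. The forward reaction must close at furan C5 and orient the alkyne so that its oxygen ends at C5 of the benzofuran.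

**Diazoketone, 9 back to 4 and 5.** The acyl–CHN2 bond is cut to acid chloride 8 and acid 7. Acid 7 is the mono-acid of diester 6, and 6 is cut at the furan–aryl bond to aryl bromide 4 and symmetric diester 5. Because 5 is symmetric, arylation of either α-C–H gives the same product. After arylation the two esters differ: the one at C3 is flanked by the aryl ring, the one at C4 is not. The forward sequence needs a mono-arylation and a site-selective saponification.

**Ring B bromide, 4 back to 1.** Electrophilic bromination of a 1,2,3-trioxygenated benzene goes next to an outer oxygen, not para to the central one. The bromine is therefore bought in place: in aldehyde 1 it is already para to the phenol. Oxidative replacement of the formyl group through formate 2 gives catechol 3, and acetal protection gives 4.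

**Alkyne, 12 back to 10.** The O–Si bond is cut to ynolate 11, which is traced to dibromoester 10 by loss of both bromines and ethoxide.

## Roads not taken

**Alternative 1:** The cut is at C3–C3a and O1–C2, giving two phenylpropanoids, methyl 5-benzyloxyferulate A1 and dihydroconiferyl alcohol A2. In the forward step Ag2O would oxidise both phenols to radicals. C8 of the A1 radical would join C5 of the A2 radical, and the ring A phenol would add to the quinone methide to give the racemic trans-dihydrobenzofuran A3. Dehydrogenation to the benzofuran, ester-to-aldehyde adjustment and debenzylation would finish the synthesis.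
- Merits: every carbon and oxygen of the target is assembled in one step from partners that are one or two steps from commerce. The route would be less than half as long as the chosen one.
- Weak points: this is a cross-coupling of two different phenoxy radicals. A1 can still dimerise through its 8–8 and 8–O–4 modes, A2 through 5–5 and O–5 modes, and only an excess of one partner biases the outcome. The two stereocentres made are destroyed again, and the dehydrogenation must spare a free para-phenol.
- Comparison: in step count this road is clearly better. The chosen plan sets against it that every bond is made at a site fixed by the substrate, with no statistical coupling to separate.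

**Alternative 2:** The cut is at O1–C2 and C2–C1' of ring B. The precursors are dibromoacrylate A4 (methyl 3,3-dibromo-2-[5-(3-silyloxypropyl)-2-hydroxy-3-methoxyphenyl]acrylate) and ring B boronate A5. Under Pd(OAc)2 with a biarylphosphine and K3PO4, the phenoxide would displace one bromine to close the furan. The remaining C–Br bond would then undergo Suzuki coupling to give benzofuran ester A6, three functional-group steps from the target.
- Merits: convergent and regiochemically unambiguous. Ring A comes from a cheap guaiacol-type phenol, and the route is probably four or five steps shorter than the chosen one.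
- Weak points: A4 requires ortho-acylation of a phenol with an oxalyl unit and dibromo-olefination of a hindered aryl ketoester, with the phenol protected and released around it. In the tandem step the C–O closure must precede the cross-coupling, otherwise diarylated or open-chain products appear.
- Comparison: in length and in precedent for each bond this road is at least as good. The chosen plan sets against it that it needs no pre-oxygenated, fully substituted ring A. The two ring A oxygens emerge already differentiated, and the C5 handle (a triflate) is open to variation late.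

**Alternative 3:** The cut is at C2–C3, C3–C3a and O1–C2, giving 2-hydroxybenzophenone A7 ((5-allyl-2-hydroxy-3-methoxyphenyl)(3,4-dibenzyloxy-5-methoxyphenyl)methanone) and ethyl diazoacetate A8. Under HBF4·OEt2, A8 would add to the ketone, ring A would shift to the diazo carbon with loss of dinitrogen, and the phenol would condense on the new ketone to give benzofuran ester A9. Hydroboration of the allyl group and the same end game would follow.
- Merits: A7 is an acylated eugenol, so the starting materials are very cheap and the furan ring forms in one step.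
- Weak points: the reaction type is secure for salicylaldehydes, where hydride migrates. A diaryl ketone is far less electrophilic, and either aryl group can migrate; migration of ring B leads off the route. Strong acid also meets an allyl group and two benzyl ethers.
- Comparison: if the insertion behaved, this road would be shorter. Its key step rests on a migratory preference that the substrate does not enforce. In the chosen plan each elementary event of the key cascade has a single possible site.

Key step: step 7

Remark: Ar stands for 3-methoxy-4,5-bis(methoxymethoxy)phenyl throughout. Compounds 1, 5, 10 and 20 are assumed to be purchasable. The target is achiral; the only stereocentre on the way, in 14, is racemic and transient.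

## Steps

Step 1
Reactants: 1 5-bromo-2-hydroxy-3-methoxybenzaldehyde
Product: 3 5-bromo-3-methoxybenzene-1,2-diol, via aryl formate 2 (not isolated)
Conditions: H2O2 (30% aq), NaOH (aq), N2, 0 °C → rt; then HCl (aq)
Reagents that add atoms: hydrogen peroxide, OO
Why: Dakin oxidation: hydroperoxide adds to the aldehyde of the ortho-hydroxybenzaldehyde, the electron-rich aryl group migrates to oxygen to give formate 2, and this is saponified in the same alkaline medium; the bromine ends para to the central oxygen, a position electrophilic bromination of the catechol would not reach.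

Step 2
Reactants: 3 5-bromo-3-methoxybenzene-1,2-diol
Product: 4 5-bromo-1-methoxy-2,3-bis(methoxymethoxy)benzene
Conditions: MOMCl, i-Pr2NEt, CH2Cl2, 0 °C → reflux
Reagents that add atoms: chloromethyl methyl ether, COCCl
Why: Williamson-type O-alkylation of both phenols; the acetal ethers carry no aromatic C–H that could compete in step 3, they survive base, fluoride, hydride and MnO2, and they fall to dilute acid at the end.

Step 3
Reactants: 4 5-bromo-1-methoxy-2,3-bis(methoxymethoxy)benzene; 5 diethyl furan-3,4-dicarboxylate (3 equiv)
Product: 6 diethyl 2-Ar-furan-3,4-dicarboxylate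
Conditions: Pd(OAc)2 (5 mol %), PCy3·HBF4 (10 mol %), PivOH (30 mol %), K2CO3, DMA, 100 °C
Reagents that add atoms: none
Why: Palladium-catalysed direct C–H arylation: 4 adds oxidatively to zerovalent palladium and the furan α-C–H is cleaved by concerted metalation–deprotonation with pivalate as proton shuttle, as in the C2 arylation of 3-furoates; the two α-positions of 5 are equivalent and acidified by the neighbouring esters, and the excess of 5 suppresses a second arylation.

Step 4
Reactants: 6 diethyl 2-Ar-furan-3,4-dicarboxylate
Product: 7 4-(ethoxycarbonyl)-5-Ar-furan-3-carboxylic acid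
Conditions: LiOH·H2O (1.05 equiv), THF/H2O, 0 °C → rt; then HCl (aq) to pH 4, 0 °C
Reagents that add atoms: lithium hydroxide, [Li+].[OH-]
Why: Site-selective saponification: the C4 ester has a hydrogen on one side, whereas the C3 ester is flanked by the twisted aryl ring and the other ester and is further deactivated by donation from the electron-rich aryl group through C2=C3, so one equivalent of hydroxide should take the C4 ester.

Step 5
Reactants: 7 4-(ethoxycarbonyl)-5-Ar-furan-3-carboxylic acid
Product: 9 ethyl 4-(2-diazoacetyl)-2-Ar-furan-3-carboxylate, via acid chloride 8 (not isolated)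
Conditions: Me2C=C(Cl)NMe2, CH2Cl2, 0 °C → rt; then CH2N2 (3 equiv), Et2O, 0 °C
Reagents that add atoms: 1-chloro-N,N,2-trimethylprop-1-en-1-amine, CC(C)=C(Cl)N(C)C (chlorine of 8 only); diazomethane, C=[N+]=[N-]
Why: The α-chloroenamine converts the acid into acid chloride 8 without releasing HCl, which keeps the acetal ethers intact, and C-acylation of diazomethane (first stage of the Arndt–Eistert sequence) gives the diazoketone while a second equivalent of diazomethane consumes the HCl formed.

Step 6
Reactants: 10 ethyl dibromoacetate
Product: 12 (ethynyloxy)triisopropylsilane, via lithium ethynolate 11 (not isolated)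
Conditions: t-BuLi (4 equiv), THF, −78 → 0 °C; then i-Pr3SiOTf, −78 °C → rt
Reagents that add atoms: tert-butyllithium, [Li]C(C)(C)C (lithium of 11 only); triisopropylsilyl trifluoromethanesulfonate, CC(C)[Si](OS(=O)(=O)C(F)(F)F)(C(C)C)C(C)C
Why: Ynolate formation by the ester-dianion route: two bromine–lithium exchanges give the α-lithio ester enolate, which expels lithium ethoxide to give ynolate 11, and the bulky silyl triflate silylates the ynolate on oxygen to give the silyl ynol ether.

Step 7
Reactants: 9 ethyl 4-(2-diazoacetyl)-2-Ar-furan-3-carboxylate; 12 (ethynyloxy)triisopropylsilane (2 equiv)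
Product: 16 ethyl 7-hydroxy-2-Ar-5-(triisopropylsilyloxy)-1-benzofuran-3-carboxylate, via furylketene 13 (not isolated), via siloxycyclobutenone 14 (not isolated), via dienylketene 15 (not isolated)
Conditions: hν (medium-pressure Hg lamp, Pyrex filter), ClCH2CH2Cl, rt; then 80 °C
Reagents that add atoms: none
Why: Light expels dinitrogen from 9 and Wolff rearrangement gives furylketene 13. Its carbonyl carbon bonds to the nucleophilic CH terminus of 12 and its CH carbon to the oxygen-bearing alkyne carbon in a [2+2] cycloaddition, which forms C6–C7 and C4–C5 and gives racemic cyclobutenone 14. On further irradiation and at 80 °C, 14 opens reversibly by a four-electron electrocyclic reaction to dienylketene 15, and only the isomer with the furan cis to the ketene arm can react further. A six-electron electrocyclisation through the furan C4=C5 bond then forms C7–C7a and closes ring A as a six-membered carbocycle, and tautomerisation of the cyclohexadienone gives phenol 16. The closest known reaction type is the photochemical Wolff variant of the Danheiser benzannulation with heteroaryl diazomethyl ketones and siloxyalkynes. No stereocentre is created in the product; the one in 14 disappears on ring opening. The step needs closure at furan C5 and not at C3, which is secured because C3 carries the ester, lies outside the C4=C5 π bond and could not aromatise. It also needs a single alkyne orientation, which is fixed by the polarity of the ynol ether and puts the silyloxy group at C5 and the free hydroxyl at C7.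

Step 8
Reactants: 16 ethyl 7-hydroxy-2-Ar-5-(triisopropylsilyloxy)-1-benzofuran-3-carboxylate
Product: 17 ethyl 7-methoxy-2-Ar-5-(triisopropylsilyloxy)-1-benzofuran-3-carboxylate
Conditions: MeI, K2CO3, acetone, 40 °C
Reagents that add atoms: iodomethane, CI
Why: Williamson methylation of the only free phenol; the hindered aryl silyl ether, the ester and the acetal ethers do not react with K2CO3 in acetone.

Step 9
Reactants: 17 ethyl 7-methoxy-2-Ar-5-(triisopropylsilyloxy)-1-benzofuran-3-carboxylate
Product: 19 ethyl 7-methoxy-2-Ar-5-(trifluoromethylsulfonyloxy)-1-benzofuran-3-carboxylate, via phenol 18 (not isolated)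
Conditions: Bu4NF (1.05 equiv), THF, 0 °C; then PhNTf2 (1.3 equiv), 0 °C → rt
Reagents that add atoms: N-phenylbis(trifluoromethanesulfonimide), O=S(=O)(N(c1ccccc1)S(=O)(=O)C(F)(F)F)C(F)(F)F
Why: Fluoride cleaves the aryl O–Si bond to the tetrabutylammonium phenoxide of 18, which is sulfonylated in the same flask by the triflimide; one equivalent of fluoride leaves the ester and acetals untouched.

Step 10
Reactants: 20 tert-butyl(dimethyl)(prop-2-en-1-yloxy)silane; 19 ethyl 7-methoxy-2-Ar-5-(trifluoromethylsulfonyloxy)-1-benzofuran-3-carboxylate
Product: 22 ethyl 5-[3-(tert-butyldimethylsilyloxy)propyl]-7-methoxy-2-Ar-1-benzofuran-3-carboxylate, via alkylborane 21 (not isolated)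
Conditions: 20, 9-BBN-H, THF, 0 °C → rt; then 19, PdCl2(dppf)·CH2Cl2 (5 mol %), K3PO4 (aq), THF/DMF, 65 °C
Reagents that add atoms: 9-borabicyclo[3.3.1]nonane, B1C2CCCC1CCC2 (boron and bicyclic frame of 21 only)
Why: Anti-Markovnikov hydroboration of the allyl ether gives primary alkylborane 21, and B-alkyl Suzuki–Miyaura coupling with the aryl triflate forms the C5–CH2 bond; the bidentate ligand favours reductive elimination over β-hydride elimination.

Step 11
Reactants: 22 ethyl 5-[3-(tert-butyldimethylsilyloxy)propyl]-7-methoxy-2-Ar-1-benzofuran-3-carboxylate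
Product: 23 {5-[3-(tert-butyldimethylsilyloxy)propyl]-7-methoxy-2-Ar-1-benzofuran-3-yl}methanol
Conditions: i-Bu2AlH (3 equiv), CH2Cl2, −78 → 0 °C; Rochelle salt (aq)
Reagents that add atoms: none
Why: Hydride reduction of the conjugated ester to the primary alcohol; silyl, acetal and methyl ethers do not react with the aluminium hydride.

Step 12
Reactants: 23 {5-[3-(tert-butyldimethylsilyloxy)propyl]-7-methoxy-2-Ar-1-benzofuran-3-yl}methanol
Product: 24 5-[3-(tert-butyldimethylsilyloxy)propyl]-7-methoxy-2-Ar-1-benzofuran-3-carbaldehyde
Conditions: MnO2 (activated, excess), CH2Cl2, rt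
Reagents that add atoms: none
Why: MnO2 oxidises only the benzylic-type benzofuran-3-ylmethanol and stops at the aldehyde; the side-chain oxygen is silylated and the catechol is still masked, so nothing else can be oxidised.

Step 13
Reactants: 24 5-[3-(tert-butyldimethylsilyloxy)propyl]-7-methoxy-2-Ar-1-benzofuran-3-carbaldehyde
Product: 25 Mururin C, 2-(3,4-dihydroxy-5-methoxyphenyl)-5-(3-hydroxypropyl)-7-methoxy-1-benzofuran-3-carbaldehyde
Conditions: HCl (1.25 M in MeOH), THF, rt → 40 °C; then H2O
Reagents that add atoms: none
Why: Acid-catalysed acetal exchange removes both methoxymethyl ethers and methanolysis removes the silyl ether in one operation; the vinylogous-formate aldehyde and the aryl methyl ethers do not react, and the catechol is released under acidic, non-oxidising conditions.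

## Compound list

1 | 5-bromo-2-hydroxy-3-methoxybenzaldehyde | COc1cc(Br)cc(C=O)c1O | starting material
2 | 5-bromo-2-hydroxy-3-methoxyphenyl formate | O=COc1cc(Br)cc(OC)c1O | intermediate
3 | 5-bromo-3-methoxybenzene-1,2-diol | COc1cc(Br)cc(O)c1O | intermediate
4 | 5-bromo-1-methoxy-2,3-bis(methoxymethoxy)benzene | COCOc1cc(Br)cc(OC)c1OCOC | intermediate
5 | diethyl furan-3,4-dicarboxylate | CCOC(=O)c1cocc1C(=O)OCC | starting material
6 | diethyl 2-[3-methoxy-4,5-bis(methoxymethoxy)phenyl]furan-3,4-dicarboxylate | CCOC(=O)c1coc(-c2cc(OC)c(OCOC)c(OCOC)c2)c1C(=O)OCC | intermediate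
7 | 4-(ethoxycarbonyl)-5-[3-methoxy-4,5-bis(methoxymethoxy)phenyl]furan-3-carboxylic acid | CCOC(=O)c1c(C(=O)O)coc1-c1cc(OC)c(OCOC)c(OCOC)c1 | intermediate
8 | ethyl 4-(chlorocarbonyl)-2-[3-methoxy-4,5-bis(methoxymethoxy)phenyl]furan-3-carboxylate | CCOC(=O)c1c(C(Cl)=O)coc1-c1cc(OC)c(OCOC)c(OCOC)c1 | intermediate
9 | ethyl 4-(2-diazoacetyl)-2-[3-methoxy-4,5-bis(methoxymethoxy)phenyl]furan-3-carboxylate | CCOC(=O)c1c(C(=O)C=[N+]=[N-])coc1-c1cc(OC)c(OCOC)c(OCOC)c1 | intermediate
10 | ethyl dibromoacetate | CCOC(=O)C(Br)Br | starting material
11 | lithium ethynolate | [Li+].[O-]C#C | intermediate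
12 | (ethynyloxy)triisopropylsilane | C#CO[Si](C(C)C)(C(C)C)C(C)C | intermediate
13 | ethyl 2-[3-methoxy-4,5-bis(methoxymethoxy)phenyl]-4-(2-oxoethenyl)furan-3-carboxylate | CCOC(=O)c1c(C=C=O)coc1-c1cc(OC)c(OCOC)c(OCOC)c1 | intermediate
14 | ethyl 2-[3-methoxy-4,5-bis(methoxymethoxy)phenyl]-4-[4-oxo-2-(triisopropylsilyloxy)cyclobut-2-en-1-yl]furan-3-carboxylate (racemic) | CCOC(=O)c1c(C2C(=O)C=C2O[Si](C(C)C)(C(C)C)C(C)C)coc1-c1cc(OC)c(OCOC)c(OCOC)c1 | intermediate
15 | ethyl 2-[3-methoxy-4,5-bis(methoxymethoxy)phenyl]-4-[(1E)-4-oxo-2-(triisopropylsilyloxy)buta-1,3-dien-1-yl]furan-3-carboxylate | CCOC(=O)c1c(/C=C(\C=C=O)O[Si](C(C)C)(C(C)C)C(C)C)coc1-c1cc(OC)c(OCOC)c(OCOC)c1 | intermediate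
16 | ethyl 7-hydroxy-2-[3-methoxy-4,5-bis(methoxymethoxy)phenyl]-5-(triisopropylsilyloxy)-1-benzofuran-3-carboxylate | CCOC(=O)c1c(-c2cc(OC)c(OCOC)c(OCOC)c2)oc2c(O)cc(O[Si](C(C)C)(C(C)C)C(C)C)cc12 | intermediate
17 | ethyl 7-methoxy-2-[3-methoxy-4,5-bis(methoxymethoxy)phenyl]-5-(triisopropylsilyloxy)-1-benzofuran-3-carboxylate | CCOC(=O)c1c(-c2cc(OC)c(OCOC)c(OCOC)c2)oc2c(OC)cc(O[Si](C(C)C)(C(C)C)C(C)C)cc12 | intermediate
18 | ethyl 5-hydroxy-7-methoxy-2-[3-methoxy-4,5-bis(methoxymethoxy)phenyl]-1-benzofuran-3-carboxylate | CCOC(=O)c1c(-c2cc(OC)c(OCOC)c(OCOC)c2)oc2c(OC)cc(O)cc12 | intermediate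
19 | ethyl 7-methoxy-2-[3-methoxy-4,5-bis(methoxymethoxy)phenyl]-5-(trifluoromethylsulfonyloxy)-1-benzofuran-3-carboxylate | CCOC(=O)c1c(-c2cc(OC)c(OCOC)c(OCOC)c2)oc2c(OC)cc(OS(=O)(=O)C(F)(F)F)cc12 | intermediate
20 | tert-butyl(dimethyl)(prop-2-en-1-yloxy)silane | C=CCO[Si](C)(C)C(C)(C)C | starting material
21 | 9-[3-(tert-butyldimethylsilyloxy)propyl]-9-borabicyclo[3.3.1]nonane | CC(C)(C)[Si](C)(C)OCCCB1C2CCCC1CCC2 | intermediate
22 | ethyl 5-[3-(tert-butyldimethylsilyloxy)propyl]-7-methoxy-2-[3-methoxy-4,5-bis(methoxymethoxy)phenyl]-1-benzofuran-3-carboxylate | CCOC(=O)c1c(-c2cc(OC)c(OCOC)c(OCOC)c2)oc2c(OC)cc(CCCO[Si](C)(C)C(C)(C)C)cc12 | intermediate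
23 | {5-[3-(tert-butyldimethylsilyloxy)propyl]-7-methoxy-2-[3-methoxy-4,5-bis(methoxymethoxy)phenyl]-1-benzofuran-3-yl}methanol | OCc1c(-c2cc(OC)c(OCOC)c(OCOC)c2)oc2c(OC)cc(CCCO[Si](C)(C)C(C)(C)C)cc12 | intermediate
24 | 5-[3-(tert-butyldimethylsilyloxy)propyl]-7-methoxy-2-[3-methoxy-4,5-bis(methoxymethoxy)phenyl]-1-benzofuran-3-carbaldehyde | O=Cc1c(-c2cc(OC)c(OCOC)c(OCOC)c2)oc2c(OC)cc(CCCO[Si](C)(C)C(C)(C)C)cc12 | intermediate
25 | Mururin C, 2-(3,4-dihydroxy-5-methoxyphenyl)-5-(3-hydroxypropyl)-7-methoxy-1-benzofuran-3-carbaldehyde | COc1cc(-c2oc3c(OC)cc(CCCO)cc3c2C=O)cc(O)c1O | target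

## Count and risks

Total: 13 steps. Longest linear sequence: 12 steps (steps 1 to 5 and 7 to 13, from 1 to 25); step 6 is a one-step side branch.

**Step 7 (key step).** The arylfuran chromophore may compete with the diazoketone for light, so that the Wolff rearrangement is slow and photodegradation of product sets in. The ketene may also be consumed by acylating the product phenol before it meets the alkyne. The fallback generates the same ketene in the dark; it sets out from 9 and returns at 16. Silver-promoted Wolff rearrangement of 9 in aqueous THF (PhCO2Ag, Et3N) would give 2-{4-(ethoxycarbonyl)-5-Ar-furan-3-yl}acetic acid F1. The α-chloroenamine of step 5 would convert it into ethyl 4-(2-chloro-2-oxoethyl)-2-Ar-furan-3-carboxylate F2. Slow addition of Et3N to F2 and 12 in toluene would give ketene 13 by dehydrochlorination, and heating would carry cyclobutenone 14 through 15 to 16.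

**Step 6.** Deprotonation of the acidic α-hydrogen may compete with the first bromine–lithium exchange, and silylation of the ynolate may occur on carbon to give a silylketene instead of the ynol ether. The fallback changes the ketenophile; it sets out from 9 and returns at 18. Benzyl alcohol, KH and trichloroethylene would give benzyl (E)-1,2-dichlorovinyl ether F3, and n-BuLi followed by methanol would give benzyl ethynyl ether F4. Benzannulation of 9 with F4 under the conditions of step 7 would give ethyl 5-(benzyloxy)-7-hydroxy-2-Ar-1-benzofuran-3-carboxylate F5. Methylation (MeI, K2CO3) would give ethyl 5-(benzyloxy)-7-methoxy-2-Ar-1-benzofuran-3-carboxylate F6. Hydrogenolysis (H2, Pd/C), which the acetal ethers survive, would release phenol 18, to be triflated with PhNTf2 and Et3N to 19.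

**Step 4.** Discrimination between the two esters may be insufficient, leading to saponification at C3 or at both sites. The fallback builds the furan with two different esters; it sets out from 4 and returns at 7.
- Bromine–lithium exchange on 4 (n-BuLi, THF, −78 °C) and carboxylation with CO2 would give 3-methoxy-4,5-bis(methoxymethoxy)benzoic acid F7.
- Activation with carbonyldiimidazole and acylation of potassium ethyl malonate with MgCl2 and Et3N would give ethyl 3-Ar-3-oxopropanoate F8.
- Feist–Benary condensation of F8 with benzyl 3-bromo-2-oxopropanoate F9 (made from bromopyruvic acid and benzyl alcohol), using pyridine and then MsCl/Et3N for the dehydration, would give 4-benzyl 3-ethyl 2-Ar-furan-3,4-dicarboxylate F10.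
- Hydrogenolysis of the benzyl ester (H2, Pd/C) would give 7.

**Step 3.** Oxidative addition of the electron-rich bromide may be slow, and the product may undergo a second arylation at C5. The fallback replaces C–H activation by a preformed organometallic; it sets out from 5 (with 4) and returns at 6. Deprotonation of 5 at C2 with TMPMgCl·LiCl (THF, −40 °C) and transmetalation with ZnCl2 would give [3,4-bis(ethoxycarbonyl)furan-2-yl]zinc chloride F11. Negishi coupling of F11 with 4 (Pd(OAc)2, a biarylphosphine, THF, 50 °C) would give 6.

## Further compounds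

F1 | step 7 | 2-{4-(ethoxycarbonyl)-5-[3-methoxy-4,5-bis(methoxymethoxy)phenyl]furan-3-yl}acetic acid | CCOC(=O)c1c(CC(=O)O)coc1-c1cc(OC)c(OCOC)c(OCOC)c1
F2 | step 7 | ethyl 4-(2-chloro-2-oxoethyl)-2-[3-methoxy-4,5-bis(methoxymethoxy)phenyl]furan-3-carboxylate | CCOC(=O)c1c(CC(Cl)=O)coc1-c1cc(OC)c(OCOC)c(OCOC)c1
F3 | step 6 | benzyl (E)-1,2-dichlorovinyl ether | Cl/C=C(/Cl)OCc1ccccc1
F4 | step 6 | benzyl ethynyl ether | C#COCc1ccccc1
F5 | step 6 | ethyl 5-(benzyloxy)-7-hydroxy-2-[3-methoxy-4,5-bis(methoxymethoxy)phenyl]-1-benzofuran-3-carboxylate | CCOC(=O)c1c(-c2cc(OC)c(OCOC)c(OCOC)c2)oc2c(O)cc(OCc3ccccc3)cc12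
F6 | step 6 | ethyl 5-(benzyloxy)-7-methoxy-2-[3-methoxy-4,5-bis(methoxymethoxy)phenyl]-1-benzofuran-3-carboxylate | CCOC(=O)c1c(-c2cc(OC)c(OCOC)c(OCOC)c2)oc2c(OC)cc(OCc3ccccc3)cc12
F7 | step 4 | 3-methoxy-4,5-bis(methoxymethoxy)benzoic acid | COCOc1cc(C(=O)O)cc(OC)c1OCOC
F8 | step 4 | ethyl 3-[3-methoxy-4,5-bis(methoxymethoxy)phenyl]-3-oxopropanoate | CCOC(=O)CC(=O)c1cc(OC)c(OCOC)c(OCOC)c1
F9 | step 4 | benzyl 3-bromo-2-oxopropanoate | O=C(CBr)C(=O)OCc1ccccc1
F10 | step 4 | 4-benzyl 3-ethyl 2-[3-methoxy-4,5-bis(methoxymethoxy)phenyl]furan-3,4-dicarboxylate | CCOC(=O)c1c(C(=O)OCc2ccccc2)coc1-c1cc(OC)c(OCOC)c(OCOC)c1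
F11 | step 3 | [3,4-bis(ethoxycarbonyl)furan-2-yl]zinc chloride | CCOC(=O)c1coc([Zn]Cl)c1C(=O)OCC
A1 | alternative 1 | methyl (E)-3-(3-benzyloxy-4-hydroxy-5-methoxyphenyl)acrylate (methyl 5-benzyloxyferulate) | COC(=O)/C=C/c1cc(OC)c(O)c(OCc2ccccc2)c1
A2 | alternative 1 | 4-(3-hydroxypropyl)-2-methoxyphenol (dihydroconiferyl alcohol) | COc1cc(CCCO)ccc1O
A3 | alternative 1 | racemic trans methyl 2-(3-benzyloxy-4-hydroxy-5-methoxyphenyl)-5-(3-hydroxypropyl)-7-methoxy-2,3-dihydrobenzofuran-3-carboxylate (one enantiomer drawn) | COC(=O)[C@@H]1[C@@H](c2cc(OC)c(O)c(OCc3ccccc3)c2)Oc2c(OC)cc(CCCO)cc21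
A4 | alternative 2 | methyl 3,3-dibromo-2-{5-[3-(tert-butyldimethylsilyloxy)propyl]-2-hydroxy-3-methoxyphenyl}acrylate | COC(=O)C(=C(Br)Br)c1cc(CCCO[Si](C)(C)C(C)(C)C)cc(OC)c1O
A5 | alternative 2 | 2-(3,4-dibenzyloxy-5-methoxyphenyl)-4,4,5,5-tetramethyl-1,3,2-dioxaborolane | COc1cc(B2OC(C)(C)C(C)(C)O2)cc(OCc2ccccc2)c1OCc1ccccc1
A6 | alternative 2 | methyl 2-(3,4-dibenzyloxy-5-methoxyphenyl)-7-methoxy-5-[3-(tert-butyldimethylsilyloxy)propyl]benzofuran-3-carboxylate | COC(=O)c1c(-c2cc(OC)c(OCc3ccccc3)c(OCc3ccccc3)c2)oc2c(OC)cc(CCCO[Si](C)(C)C(C)(C)C)cc12
A7 | alternative 3 | (5-allyl-2-hydroxy-3-methoxyphenyl)(3,4-dibenzyloxy-5-methoxyphenyl)methanone | C=CCc1cc(OC)c(O)c(C(=O)c2cc(OC)c(OCc3ccccc3)c(OCc3ccccc3)c2)c1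
A8 | alternative 3 | ethyl diazoacetate | CCOC(=O)C=[N+]=[N-]
A9 | alternative 3 | ethyl 5-allyl-2-(3,4-dibenzyloxy-5-methoxyphenyl)-7-methoxybenzofuran-3-carboxylate | CCOC(=O)c1c(-c2cc(OC)c(OCc3ccccc3)c(OCc3ccccc3)c2)oc2c(OC)cc(CC=C)cc12
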